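**Retrosynthetic overview**

1. Ring D (the oxepane) is closed last by forming the C3–C4 bond: a samarium diiodide Barbier cyclization of seco iodo aldehyde 28 (primary iodide at C4, aldehyde at C3) should give the target directly, with no protecting groups.
2. Enabling feature: C3 sits between C4 and the quaternary ether carbon C2 (gem-dimethyl, bound to O1), so it can be carried as a non-enolizable neopentyl aldehyde; the O1–C9a and C5–C5a bonds are trans-diequatorial on the chair of ring C, which holds C3 and C4 within reach for a chair-like seven-membered closure.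
3. Both tertiary carbinols (C7 of ring C, d-C5 of the decalin) come from one double methylenation and one double Mukaiyama hydration of diketone 24; the C4 iodide comes from the C5a vinyl group.
4. The ethylene bridge is made by a decarboxylative Giese union of decalin acid 20 with α-methylene ketone 12 (ring C: quinone monoketal, CBS reduction, O–H insertion, anti-selective vinyl conjugate addition, Mannich methylenation).
5. Ring order: ring C (from the arene 1), ring B (bought as enone 16), ring A (asymmetric Diels–Alder of 15 with 16), ring D last (step 21).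

Key step: step 21

Remark: rings C and D use 1-benzoxepine numbering (O1, C2, C3, C4, C5, C5a, C6, C7, C8, C9, C9a); decalin atoms use naphthalene numbering with the prefix d (d-C1 to d-C8a); ring A is the cyclohexene, ring B the decalin cyclohexanol, ring C the cyclohexane, ring D the oxepane.

**Route**

Step 1
Reactants: 1 4-methoxy-2-methylphenol
Product: 2 4,4-dimethoxy-2-methylcyclohexa-2,5-dien-1-one
Conditions: PhI(OAc)2, MeOH, 0 °C
Reagents that add atoms: methanol (CO)
Why: Oxidative dearomatization of a para-alkoxyphenol with a hypervalent iodine reagent in methanol traps the phenoxenium ion at C4 as the dimethyl ketal (quinone monoketal formation); no stereocenter is formed.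

Step 2
Reactants: 2 4,4-dimethoxy-2-methylcyclohexa-2,5-dien-1-one
Product: 3 4,4-dimethoxy-2-methylcyclohex-2-en-1-one
Conditions: H2 (1 atm), RhCl(PPh3)3 (3 mol %), toluene, rt
Reagents that add atoms: none
Why: Homogeneous hydrogenation should saturate the unsubstituted C5=C6 double bond well before the methyl-bearing C2=C3 bond (steric discrimination in a chemoselective alkene hydrogenation), leaving the ketal intact.

Step 3
Reactants: 3 4,4-dimethoxy-2-methylcyclohex-2-en-1-one
Product: 4 (1S)-4,4-dimethoxy-2-methylcyclohex-2-en-1-ol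
Conditions: (R)-2-methyl-CBS-oxazaborolidine (10 mol %), BH3·SMe2, THF, –20 °C
Reagents that add atoms: none
Why: Corey–Bakshi–Shibata reduction of a 2-substituted cyclohexenone, in which the α-methylvinyl arm acts as the large group, so the (R)-catalyst should deliver hydride to give the (S)-carbinol that becomes C9a.

Step 4
Reactants: 4 (1S)-4,4-dimethoxy-2-methylcyclohex-2-en-1-ol
Product: 5 ethyl 2-{[(1S)-4,4-dimethoxy-2-methylcyclohex-2-en-1-yl]oxy}acetate
Conditions: N2CHCO2Et, Rh2(OAc)4 (1 mol %), CH2Cl2, rt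
Reagents that add atoms: ethyl diazoacetate (CCOC(=O)C=[N+]=[N-])
Why: Rhodium carbenoid O–H insertion alkylates the hindered allylic alcohol under neutral conditions that touch neither the ketal nor the stereocenter.

Step 5
Reactants: 5 ethyl 2-{[(1S)-4,4-dimethoxy-2-methylcyclohex-2-en-1-yl]oxy}acetate
Product: 7 ethyl 2-{[(1S)-4,4-dimethoxy-2-methylcyclohex-2-en-1-yl]oxy}-2-methylpropanoate, via monomethyl ester 6 (not isolated)
Conditions: LiN(i-Pr)2, THF, –78 °C; CH3I; then LiN(i-Pr)2, –78 °C; CH3I, –78 → 0 °C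
Reagents that add atoms: iodomethane (CI)
Why: Two consecutive ester enolate alkylations build the gem-dimethyl carbon C2; at –78 °C C-methylation of the lithium enolate should outrun its [2,3]-Wittig shift, and the new carbon ends up achiral.

Step 6
Reactants: 7 ethyl 2-{[(1S)-4,4-dimethoxy-2-methylcyclohex-2-en-1-yl]oxy}-2-methylpropanoate
Product: 8 ethyl 2-methyl-2-{[(1S)-2-methyl-4-oxocyclohex-2-en-1-yl]oxy}propanoate
Conditions: (CO2H)2, acetone/H2O, rt
Reagents that add atoms: water (O)
Why: Mild acid hydrolysis of the dimethyl ketal unmasks the C7 ketone in conjugation with the trisubstituted alkene (acetal hydrolysis); the ether stereocenter is not enolizable and the hindered ester survives.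

Step 7
Reactants: 8 ethyl 2-methyl-2-{[(1S)-2-methyl-4-oxocyclohex-2-en-1-yl]oxy}propanoate
Product: 9 ethyl 2-{[(1S,2S)-2-ethenyl-2-methyl-4-[(trimethylsilyl)oxy]cyclohex-3-en-1-yl]oxy}-2-methylpropanoate
Conditions: CH2=CHMgBr, CuBr·SMe2 (10 mol %), Me3SiCl, HMPA, THF, –78 °C; Et3N
Reagents that add atoms: vinylmagnesium bromide (C=C[Mg]Br); chlorotrimethylsilane (C[Si](C)(C)Cl)
Why: Copper-catalysed conjugate addition with silyl chloride acceleration forms the quaternary centre C5a, the vinyl group entering anti to the neighbouring C9a alkoxy group (trans rule for 4-alkoxycyclohexenones), and silyl trapping fixes the enolate regiochemistry at C6=C7.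

Step 8
Reactants: 9 ethyl 2-{[(1S,2S)-2-ethenyl-2-methyl-4-[(trimethylsilyl)oxy]cyclohex-3-en-1-yl]oxy}-2-methylpropanoate
Product: 12 ethyl 2-{[(1S,2S)-2-ethenyl-2-methyl-3-methylidene-4-oxocyclohexyl]oxy}-2-methylpropanoate, via Mannich base 10 (not isolated), via ammonium iodide 11 (not isolated)
Conditions: [CH2=NMe2]I, CH2Cl2, rt; then CH3I; then DBU, rt
Reagents that add atoms: N,N-dimethylmethyleneiminium iodide (C=[N+](C)C.[I-])
Why: Regiospecific Mannich reaction of the silyl enol ether at C6, quaternisation and base-induced elimination (α-methylenation) give the exocyclic enone whose methylene carbon becomes the ring C end of the ethylene bridge.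

Step 9
Reactants: 13 methyl 4-chloro-4-oxobutanoate
Product: 14 methyl 4-oxohex-5-enoate
Conditions: n-Bu3SnCH=CH2, PdCl2(PPh3)2 (2 mol %), toluene, 60 °C
Reagents that add atoms: tributyl(vinyl)stannane (C=C[Sn](CCCC)(CCCC)CCCC)
Why: Stille acylation of an acid chloride gives the vinyl ketone without touching the methyl ester.

Step 10
Reactants: 14 methyl 4-oxohex-5-enoate
Product: 15 methyl (3Z)-4-[(tert-butyldimethylsilyl)oxy]hexa-3,5-dienoate
Conditions: t-BuMe2SiOTf, Et3N, CH2Cl2, 0 °C
Reagents that add atoms: tert-butyldimethylsilyl trifluoromethanesulfonate (CC(C)(C)[Si](C)(C)OS(=O)(=O)C(F)(F)F)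
Why: Soft enolisation and silylation on the only enolisable side of the vinyl ketone give the 2-silyloxydiene, for which the (Z)-enol ether is the normal outcome with a silyl triflate and an amine.

Step 11
Reactants: 15 methyl (3Z)-4-[(tert-butyldimethylsilyl)oxy]hexa-3,5-dienoate; 16 4,4-dimethylcyclohex-2-en-1-one
Product: 17 methyl 2-[(1S,4aS,8aR)-2-[(tert-butyldimethylsilyl)oxy]-8,8-dimethyl-5-oxo-1,4,4a,5,6,7,8,8a-octahydronaphthalen-1-yl]acetate
Conditions: AlBr3-activated (S)-o-tolyl-CBS-oxazaborolidine (10 mol %), CH2Cl2, –40 °C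
Reagents that add atoms: none
Why: Lewis acid catalysed Diels–Alder reaction of a 2-silyloxydiene with a cyclic enone under chiral oxazaborolidinium catalysis: the silyloxy group makes the substituted diene terminus nucleophilic so that it bonds to the β-carbon next to the gem-dimethyl group, suprafacial addition gives the cis ring fusion, the endo transition state with the (Z)-diene places H-1 cis to H-4a and H-8a, and the catalyst selects the enone face (the enantiomeric catalyst is taken if the sense of induction turns out opposite).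

Step 12
Reactants: 17 methyl 2-[(1S,4aS,8aR)-2-[(tert-butyldimethylsilyl)oxy]-8,8-dimethyl-5-oxo-1,4,4a,5,6,7,8,8a-octahydronaphthalen-1-yl]acetate
Product: 18 methyl 2-[(1S,4aS,8aR)-8,8-dimethyl-5-oxo-2-{[(trifluoromethyl)sulfonyl]oxy}-1,4,4a,5,6,7,8,8a-octahydronaphthalen-1-yl]acetate
Conditions: CsF, PhNTf2, DME, rt
Reagents that add atoms: N-phenylbis(trifluoromethanesulfonimide) (O=S(=O)(N(c1ccccc1)S(=O)(=O)C(F)(F)F)C(F)(F)F)
Why: Fluoride-induced exchange of silyl for triflyl converts the silyl enol ether regiospecifically into the d-C2=d-C3 enol triflate without enolising the ring B ketone.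

Step 13
Reactants: 18 methyl 2-[(1S,4aS,8aR)-8,8-dimethyl-5-oxo-2-{[(trifluoromethyl)sulfonyl]oxy}-1,4,4a,5,6,7,8,8a-octahydronaphthalen-1-yl]acetate
Product: 19 methyl 2-[(1S,4aS,8aR)-2,8,8-trimethyl-5-oxo-1,4,4a,5,6,7,8,8a-octahydronaphthalen-1-yl]acetate
Conditions: CH3ZnCl, Pd(PPh3)4 (5 mol %), THF, 0 °C → rt
Reagents that add atoms: methylzinc chloride (C[Zn]Cl)
Why: Negishi coupling of the enol triflate installs the vinylic methyl group with retention of the double bond position and tolerates the ketone and the ester.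

Step 14
Reactants: 19 methyl 2-[(1S,4aS,8aR)-2,8,8-trimethyl-5-oxo-1,4,4a,5,6,7,8,8a-octahydronaphthalen-1-yl]acetate
Product: 20 2-[(1S,4aS,8aR)-2,8,8-trimethyl-5-oxo-1,4,4a,5,6,7,8,8a-octahydronaphthalen-1-yl]acetic acid
Conditions: Me3SnOH, ClCH2CH2Cl, 80 °C; aq. HCl
Reagents that add atoms: trimethyltin hydroxide (C[Sn](C)(C)O)
Why: Trimethyltin hydroxide cleaves the methyl ester under nearly neutral conditions (mild ester hydrolysis), so the cis ring fusion α to the ketone should not epimerise.

Step 15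
Reactants: 20 2-[(1S,4aS,8aR)-2,8,8-trimethyl-5-oxo-1,4,4a,5,6,7,8,8a-octahydronaphthalen-1-yl]acetic acid; 12 ethyl 2-{[(1S,2S)-2-ethenyl-2-methyl-3-methylidene-4-oxocyclohexyl]oxy}-2-methylpropanoate
Product: 22 ethyl 2-({(1S,2S,3S)-2-ethenyl-2-methyl-4-oxo-3-[2-((1S,4aS,8aR)-2,8,8-trimethyl-5-oxo-1,4,4a,5,6,7,8,8a-octahydronaphthalen-1-yl)ethyl]cyclohexyl}oxy)-2-methylpropanoate, via phthalimidyl ester 21 (not isolated)
Conditions: N-hydroxyphthalimide, i-PrN=C=N-i-Pr, DMAP (cat.), CH2Cl2, rt; then 12, Ru(bpy)3(PF6)2 (1 mol %), Hantzsch ester, i-Pr2NEt, CH2Cl2/THF, blue LED, rt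
Reagents that add atoms: none
Why: Decarboxylative Giese addition: single-electron reduction of the redox-active ester releases the primary radical, which adds to the unhindered methylene terminus of enone 12, and hydrogen is then delivered axially to C6 from the face opposite the axial C5a methyl, giving the equatorial side chain (trans to the C5a vinyl group), which is also the thermodynamically preferred epimer.

Step 16
Reactants: 22 ethyl 2-({(1S,2S,3S)-2-ethenyl-2-methyl-4-oxo-3-[2-((1S,4aS,8aR)-2,8,8-trimethyl-5-oxo-1,4,4a,5,6,7,8,8a-octahydronaphthalen-1-yl)ethyl]cyclohexyl}oxy)-2-methylpropanoate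
Product: 24 ethyl 2-({(1S,2S,3S)-2-(2-hydroxyethyl)-2-methyl-4-oxo-3-[2-((1S,4aS,8aR)-2,8,8-trimethyl-5-oxo-1,4,4a,5,6,7,8,8a-octahydronaphthalen-1-yl)ethyl]cyclohexyl}oxy)-2-methylpropanoate, via pinacol boronate 23 (not isolated)
Conditions: HBpin, RhCl(PPh3)3 (3 mol %), THF, rt; then H2O2, pH 7 buffer, 0 °C
Reagents that add atoms: hydrogen peroxide (OO)
Why: Rhodium-catalysed hydroboration is selective for the monosubstituted alkene over both ketones and the trisubstituted ring A alkene and is anti-Markovnikov, so oxidation gives the primary alcohol at C4.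

Step 17
Reactants: 24 ethyl 2-({(1S,2S,3S)-2-(2-hydroxyethyl)-2-methyl-4-oxo-3-[2-((1S,4aS,8aR)-2,8,8-trimethyl-5-oxo-1,4,4a,5,6,7,8,8a-octahydronaphthalen-1-yl)ethyl]cyclohexyl}oxy)-2-methylpropanoate
Product: 25 bis(methylidene) analogue of 24 (C7 and d-C5 carbonyls both replaced by C=CH2, all stereocenters as in 24)
Conditions: Zn, CH2Br2, TiCl4, THF/CH2Cl2, 0 °C → rt
Reagents that add atoms: dibromomethane (BrCBr)
Why: Non-basic titanium–zinc methylenation converts both hindered, enolisable ketones into exocyclic methylenes without epimerising C6 or d-C4a.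

Step 18
Reactants: 25 bis(methylidene) analogue of 24
Product: 26 seco triol ester (ethyl 2-methylpropanoate ether at C9a, 2-hydroxyethyl at C5a, tertiary carbinols at C7 and d-C5 with the target configuration)
Conditions: Co(acac)2 (20 mol %), PhSiH3, O2 (1 atm), i-PrOH, rt
Reagents that add atoms: dioxygen (O=O)
Why: Mukaiyama hydration by hydrogen atom transfer to the two 1,1-disubstituted alkenes, which react faster than the trisubstituted ring A alkene; each tertiary radical should be trapped by O2 from its open face, equatorially at C7 (away from the axial C5a methyl) and from the convex face of the cis-decalin at d-C5, which places both methyl groups as in the target.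

Step 19
Reactants: 26 seco triol ester
Product: 27 seco iodo ester (primary iodide at C4, otherwise as 26)
Conditions: I2, PPh3, imidazole, CH2Cl2, 0 °C
Reagents that add atoms: iodine (II)
Why: Appel-type iodination is selective for the primary hydroxyl; the two tertiary alcohols should not react.

Step 20
Reactants: 27 seco iodo ester
Product: 28 seco iodo aldehyde (aldehyde at C3, iodide at C4, free tertiary alcohols at C7 and d-C5)
Conditions: i-Bu2AlH (5 equiv), CH2Cl2, –78 °C; aq. KNaC4H4O6
Reagents that add atoms: none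
Why: Partial reduction of the α-alkoxy ester should stop at the aldehyde because the chelated aluminium hemiacetal is stable at –78 °C; the alkyl iodide is not affected.

Step 21
Reactants: 28 seco iodo aldehyde
Product: 29 target
Conditions: SmI2 (4 equiv), HMPA (16 equiv), THF, 0 °C, slow addition of 28 (final 2 mM)
Reagents that add atoms: none
Why: Samarium diiodide with HMPA reduces the primary C4 iodide to the alkyl radical and then to the alkylsamarium, which adds to the C3 aldehyde in the same molecule, and the samarium alkoxide is protonated on work-up (intramolecular Barbier reaction). The closest known reaction type is the samarium diiodide promoted Barbier cyclization of ω-iodo carbonyl compounds, which is used for five- to eight-membered carbinols. Ring D closes in the 7-exo-trig mode, the C4 nucleophile attacking the exocyclic C=O. The new stereocenter C3 is controlled by the trans-fused chair of ring C: in the chair-like seven-membered transition state the samarium-bound oxygen should sit pseudo-equatorial, away from the axial C5a methyl, so the hydroxyl ends up trans to that methyl as in the target, whereas hydride reduction of the corresponding ketone would be expected to come from the face away from that methyl and give the epimer. The step needs iodide reduction to outrun ketyl formation, which HMPA, the neopentyl non-enolizable aldehyde (no aldol, slow pinacol coupling) and high dilution should secure; no 5-exo radical acceptor is left because C7 is already sp3, and the free tertiary alcohols and the ring A alkene are inert to divalent samarium.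

**Compound list**

1 | 4-methoxy-2-methylphenol | Cc1cc(OC)ccc1O | starting material
2 | 4,4-dimethoxy-2-methylcyclohexa-2,5-dien-1-one | CC1=CC(OC)(OC)C=CC1=O | intermediate
3 | 4,4-dimethoxy-2-methylcyclohex-2-en-1-one | CC1=CC(OC)(OC)CCC1=O | intermediate
4 | (1S)-4,4-dimethoxy-2-methylcyclohex-2-en-1-ol | O[C@@H]1C(C)=CC(OC)(OC)CC1 | intermediate
5 | ethyl 2-{[(1S)-4,4-dimethoxy-2-methylcyclohex-2-en-1-yl]oxy}acetate | CCOC(=O)CO[C@@H]1C(C)=CC(OC)(OC)CC1 | intermediate
6 | ethyl 2-{[(1S)-4,4-dimethoxy-2-methylcyclohex-2-en-1-yl]oxy}propanoate (both epimers at the propanoate C2; not isolated) | CCOC(=O)C(C)O[C@@H]1C(C)=CC(OC)(OC)CC1 | intermediate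
7 | ethyl 2-{[(1S)-4,4-dimethoxy-2-methylcyclohex-2-en-1-yl]oxy}-2-methylpropanoate | CCOC(=O)C(C)(C)O[C@@H]1C(C)=CC(OC)(OC)CC1 | intermediate
8 | ethyl 2-methyl-2-{[(1S)-2-methyl-4-oxocyclohex-2-en-1-yl]oxy}propanoate | CCOC(=O)C(C)(C)O[C@@H]1C(C)=CC(=O)CC1 | intermediate
9 | ethyl 2-{[(1S,2S)-2-ethenyl-2-methyl-4-[(trimethylsilyl)oxy]cyclohex-3-en-1-yl]oxy}-2-methylpropanoate (vinyl trans to the ether oxygen) | CCOC(=O)C(C)(C)O[C@@H]1[C@@](C)(C=C)C=C(O[Si](C)(C)C)CC1 | intermediate
10 | Mannich base: 3-[(dimethylamino)methyl] ketone from 9 (epimers at the aminomethyl-bearing carbon; not isolated) | CCOC(=O)C(C)(C)O[C@@H]1[C@@](C)(C=C)C(CN(C)C)C(=O)CC1 | intermediate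
11 | trimethylammonium iodide of 10 (not isolated) | CCOC(=O)C(C)(C)O[C@@H]1[C@@](C)(C=C)C(C[N+](C)(C)C)C(=O)CC1.[I-] | intermediate
12 | ethyl 2-{[(1S,2S)-2-ethenyl-2-methyl-3-methylidene-4-oxocyclohexyl]oxy}-2-methylpropanoate | CCOC(=O)C(C)(C)O[C@@H]1[C@@](C)(C=C)C(=C)C(=O)CC1 | intermediate
13 | methyl 4-chloro-4-oxobutanoate | COC(=O)CCC(Cl)=O | starting material
14 | methyl 4-oxohex-5-enoate | COC(=O)CCC(=O)C=C | intermediate
15 | methyl (3Z)-4-[(tert-butyldimethylsilyl)oxy]hexa-3,5-dienoate | COC(=O)C/C=C(\O[Si](C)(C)C(C)(C)C)C=C | intermediate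
16 | 4,4-dimethylcyclohex-2-en-1-one | CC1(C)CCC(=O)C=C1 | starting material
17 | methyl 2-[(1S,4aS,8aR)-2-[(tert-butyldimethylsilyl)oxy]-8,8-dimethyl-5-oxo-1,4,4a,5,6,7,8,8a-octahydronaphthalen-1-yl]acetate (cis-fused; H-1, H-4a, H-8a all cis) | CC(C)(C)[Si](C)(C)OC1=CC[C@H]2[C@@H]([C@@H]1CC(=O)OC)C(C)(C)CCC2=O | intermediate
18 | methyl 2-[(1S,4aS,8aR)-8,8-dimethyl-5-oxo-2-{[(trifluoromethyl)sulfonyl]oxy}-1,4,4a,5,6,7,8,8a-octahydronaphthalen-1-yl]acetate | O=S(=O)(OC1=CC[C@H]2[C@@H]([C@@H]1CC(=O)OC)C(C)(C)CCC2=O)C(F)(F)F | intermediate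
19 | methyl 2-[(1S,4aS,8aR)-2,8,8-trimethyl-5-oxo-1,4,4a,5,6,7,8,8a-octahydronaphthalen-1-yl]acetate | CC1=CC[C@H]2[C@@H]([C@@H]1CC(=O)OC)C(C)(C)CCC2=O | intermediate
20 | 2-[(1S,4aS,8aR)-2,8,8-trimethyl-5-oxo-1,4,4a,5,6,7,8,8a-octahydronaphthalen-1-yl]acetic acid | CC1=CC[C@H]2[C@@H]([C@@H]1CC(=O)O)C(C)(C)CCC2=O | intermediate
21 | 1,3-dioxoisoindolin-2-yl ester of acid 20 (not isolated) | CC1=CC[C@H]2[C@@H]([C@@H]1CC(=O)ON1C(=O)c3ccccc3C1=O)C(C)(C)CCC2=O | intermediate
22 | ethyl 2-({(1S,2S,3S)-2-ethenyl-2-methyl-4-oxo-3-[2-((1S,4aS,8aR)-2,8,8-trimethyl-5-oxo-1,4,4a,5,6,7,8,8a-octahydronaphthalen-1-yl)ethyl]cyclohexyl}oxy)-2-methylpropanoate | CC1=CC[C@H]2[C@@H]([C@@H]1CC[C@H]1[C@](C)(C=C)[C@@H](OC(C)(C)C(=O)OCC)CCC1=O)C(C)(C)CCC2=O | intermediate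
23 | pinacol boronate from hydroboration of the vinyl group of 22 (not isolated) | CC1=CC[C@H]2[C@@H]([C@@H]1CC[C@H]1[C@](C)(CCB3OC(C)(C)C(C)(C)O3)[C@@H](OC(C)(C)C(=O)OCC)CCC1=O)C(C)(C)CCC2=O | intermediate
24 | ethyl 2-({(1S,2S,3S)-2-(2-hydroxyethyl)-2-methyl-4-oxo-3-[2-((1S,4aS,8aR)-2,8,8-trimethyl-5-oxo-1,4,4a,5,6,7,8,8a-octahydronaphthalen-1-yl)ethyl]cyclohexyl}oxy)-2-methylpropanoate | CC1=CC[C@H]2[C@@H]([C@@H]1CC[C@H]1[C@](C)(CCO)[C@@H](OC(C)(C)C(=O)OCC)CCC1=O)C(C)(C)CCC2=O | intermediate
25 | bis(methylidene) analogue of 24 (C=CH2 at C7 and d-C5) | CC1=CC[C@H]2[C@@H]([C@@H]1CC[C@H]1[C@](C)(CCO)[C@@H](OC(C)(C)C(=O)OCC)CCC1=C)C(C)(C)CCC2=C | intermediate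
26 | seco triol ester (tertiary carbinols at C7 and d-C5, primary alcohol at C4, ethyl ester at C3) | CC1=CC[C@H]2[C@@H]([C@@H]1CC[C@H]1[C@](C)(CCO)[C@@H](OC(C)(C)C(=O)OCC)CC[C@]1(C)O)C(C)(C)CC[C@]2(C)O | intermediate
27 | seco iodo ester (primary iodide at C4) | CC1=CC[C@H]2[C@@H]([C@@H]1CC[C@H]1[C@](C)(CCI)[C@@H](OC(C)(C)C(=O)OCC)CC[C@]1(C)O)C(C)(C)CC[C@]2(C)O | intermediate
28 | seco iodo aldehyde (aldehyde at C3, iodide at C4) | CC1=CC[C@H]2[C@@H]([C@@H]1CC[C@H]1[C@](C)(CCI)[C@@H](OC(C)(C)C=O)CC[C@]1(C)O)C(C)(C)CC[C@]2(C)O | intermediate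
29 | target | CC1=CC[C@H]2[C@@H]([C@@H]1CC[C@H]1[C@]3(C)CC[C@H](O)C(C)(C)O[C@H]3CC[C@]1(C)O)C(C)(C)CC[C@]2(C)O | target

**Step count and risks**

Total step count: 21. Longest linear sequence: 15 steps (steps 1 to 8, then 15 to 21).

Steps most likely to fail:

Step 11 (asymmetric Diels–Alder). The chiral Lewis acid may activate the hindered enone too weakly for bond formation at the neopentyl β-carbon, or may differentiate the two enone faces poorly, so that 17 forms slowly or with low enantiomeric purity. The fallback sets out from 15 and 16. The cycloaddition is run with the achiral mixed Lewis acid AlBr3/AlMe3 (toluene/CH2Cl2, –5 °C), a combination used for hindered silyloxydiene–cyclohexenone pairs, and should give 17 as a racemate together with the (1R,4aR,8aS)-cycloadduct F1. The racemate is taken through steps 12 to 14 unchanged, so that the enantiomeric triflate F2, the enantiomeric methyl alkene ester F3 and the enantiomeric acid F4 accompany 18, 19 and 20. The racemic acid is then resolved by crystallization with 1-phenylethylamine (EtOAc/hexane), used as whichever enantiomer forms the less soluble salt with 20: the 1-phenylethylammonium salt of 20 F5 is collected while the 1-phenylethylammonium salt of the enantiomeric acid F6 stays in the mother liquor (the solubilities are to be established on the first run). Aqueous KHSO4 releases the acid, and the route is rejoined at 20.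

Step 21 (key ring closure). One-electron reduction of the α-alkoxy aldehyde may outrun reduction of the iodide, leading to pinacol coupling or loss of the α-alkoxy group, or the addition may proceed with poor facial control at C3. The fallback changes the polarity generation from reductive to anionic and sets out from iodide 27. Displacement with PhSO2Na (DMF, 60 °C) should give the C4 phenyl sulfone ester F7, and i-Bu2AlH (CH2Cl2, –78 °C) the C4 phenyl sulfone aldehyde F8. LiN(i-Pr)2 (3.5 equiv, THF, –78 °C) then closes ring D by addition of the α-sulfonyl carbanion at C4 to the C3 aldehyde (Julia-type addition, reversible, so the more stable carbinol is expected), giving the 4-(phenylsulfonyl) derivative of the target F9. Reductive desulfonylation (Mg, MeOH, rt) returns to 29.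

Step 18 (double hydration). Hydrogen atom transfer may also reach the trisubstituted ring A alkene, or oxygen trapping may take the wrong face at C7 or d-C5. The fallback replaces the radical hydration by an ionic Markovnikov hydration and sets out from 25. Silylation (t-BuMe2SiCl, imidazole, DMF) gives the C4 tert-butyldimethylsilyl ether of 25 F10, which prevents the primary hydroxyl from closing a cyclic ether. Oxymercuration–demercuration (Hg(OAc)2, THF/H2O; then NaBH4, NaOH), in which water opens each mercurinium ion at the tertiary carbon from the less hindered face, should give the C4 tert-butyldimethylsilyl ether of 26 F11. n-Bu4NF (THF) returns to 26.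

**Further compounds**

F1 | step 11 | methyl 2-[(1R,4aR,8aS)-2-[(tert-butyldimethylsilyl)oxy]-8,8-dimethyl-5-oxo-1,4,4a,5,6,7,8,8a-octahydronaphthalen-1-yl]acetate (enantiomer of 17) | CC(C)(C)[Si](C)(C)OC1=CC[C@@H]2[C@H]([C@H]1CC(=O)OC)C(C)(C)CCC2=O
F2 | step 11 | methyl 2-[(1R,4aR,8aS)-8,8-dimethyl-5-oxo-2-{[(trifluoromethyl)sulfonyl]oxy}-1,4,4a,5,6,7,8,8a-octahydronaphthalen-1-yl]acetate (enantiomer of 18) | O=S(=O)(OC1=CC[C@@H]2[C@H]([C@H]1CC(=O)OC)C(C)(C)CCC2=O)C(F)(F)F
F3 | step 11 | methyl 2-[(1R,4aR,8aS)-2,8,8-trimethyl-5-oxo-1,4,4a,5,6,7,8,8a-octahydronaphthalen-1-yl]acetate (enantiomer of 19) | CC1=CC[C@@H]2[C@H]([C@H]1CC(=O)OC)C(C)(C)CCC2=O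
F4 | step 11 | 2-[(1R,4aR,8aS)-2,8,8-trimethyl-5-oxo-1,4,4a,5,6,7,8,8a-octahydronaphthalen-1-yl]acetic acid (enantiomer of 20) | CC1=CC[C@@H]2[C@H]([C@H]1CC(=O)O)C(C)(C)CCC2=O
F5 | step 11 | 1-phenylethylammonium salt of 20 (amine stereocenter left unspecified in the SMILES of F5 and F6) | CC1=CC[C@H]2[C@@H]([C@@H]1CC(=O)[O-])C(C)(C)CCC2=O.CC([NH3+])c1ccccc1
F6 | step 11 | 1-phenylethylammonium salt of the enantiomeric acid | CC1=CC[C@@H]2[C@H]([C@H]1CC(=O)[O-])C(C)(C)CCC2=O.CC([NH3+])c1ccccc1
F7 | step 21 | C4 phenyl sulfone ester (27 with I replaced by SO2Ph) | CC1=CC[C@H]2[C@@H]([C@@H]1CC[C@H]1[C@](C)(CCS(=O)(=O)c3ccccc3)[C@@H](OC(C)(C)C(=O)OCC)CC[C@]1(C)O)C(C)(C)CC[C@]2(C)O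
F8 | step 21 | C4 phenyl sulfone aldehyde (28 with I replaced by SO2Ph) | CC1=CC[C@H]2[C@@H]([C@@H]1CC[C@H]1[C@](C)(CCS(=O)(=O)c3ccccc3)[C@@H](OC(C)(C)C=O)CC[C@]1(C)O)C(C)(C)CC[C@]2(C)O
F9 | step 21 | 4-(phenylsulfonyl) derivative of the target (C4 epimers) | CC1=CC[C@H]2[C@@H]([C@@H]1CC[C@H]1[C@]3(C)CC(S(=O)(=O)c4ccccc4)[C@H](O)C(C)(C)O[C@H]3CC[C@]1(C)O)C(C)(C)CC[C@]2(C)O
F10 | step 18 | C4 tert-butyldimethylsilyl ether of 25 | CC1=CC[C@H]2[C@@H]([C@@H]1CC[C@H]1[C@](C)(CCO[Si](C)(C)C(C)(C)C)[C@@H](OC(C)(C)C(=O)OCC)CCC1=C)C(C)(C)CCC2=C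
F11 | step 18 | C4 tert-butyldimethylsilyl ether of 26 | CC1=CC[C@H]2[C@@H]([C@@H]1CC[C@H]1[C@](C)(CCO[Si](C)(C)C(C)(C)C)[C@@H](OC(C)(C)C(=O)OCC)CC[C@]1(C)O)C(C)(C)CC[C@]2(C)O
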